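**Retrosynthetic overview**
1. The 3-angelate C–O bond is made last, from the 3S alcohol, which comes from the 3-ketone by reagent-controlled reduction.
2. Key C–O disconnection: the C8–O(senecioate) and C3=O groups come from the C3–C8 fusion bond of a trans-decalin tertiary alcohol. C8 shifts oxidatively from C3 to oxygen with retention, and this opens the ten-membered ring.
3. The decalin comes from 9-O-acetylation, a 9-OH-directed 1,10-epoxidation, and ring-closing metathesis to ring B. The two metathesis arms are an allyl group (Grignard addition at C3=O) and a methallyl group (syn aldol with methacrolein at C8).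
4. Ring A, C7 and the cis 4,5-oxirane come from (S)-carvone and H2O2/NaOH.
5. Ring order: ring A (bought), 4,5-oxirane, ring B, 1,10-oxirane, then the ten-membered ring by loss of the shared bond.

Assumption: the SMILES is read literally, so in each oxirane the two ring-carbon substituents are cis (H and CH3 cis). Both oxiranes therefore derive from Z ring olefins.

Locants for all compounds follow the germacrane numbering of the target: C7 isopropenyl, C8 O-senecioyl, C9 O-acetyl, C10(CH3)/C1 oxirane, C2H2, C3 O-angeloyl, C4(CH3)/C5 oxirane, C6H2. The target is 1R,3S,4S,5S,7R,8S,9S,10R.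

**Step 1**
Reactants: 1 (S)-(+)-carvone
Product: 2 (1S,4S,6S)-1-methyl-4-(prop-1-en-2-yl)-7-oxabicyclo[4.1.0]heptan-2-one (carvone oxide; oxirane trans to isopropenyl)
Conditions: 30% aq H2O2, NaOH (0.3 equiv), MeOH, 0 °C
Reagents that add atoms: hydrogen peroxide, OO
Why: Weitz–Scheffer nucleophilic epoxidation touches only the enone C=C; hydroperoxide adds anti to the C7 isopropenyl group, which sets 4S,5S, and because the ring olefin is Z the oxirane carries C3 and C6 cis as the target requires.

**Step 2**
Reactants: 2 carvone oxide; 3 methacrolein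
Product: 6 syn-aldol adduct (1S,3S,4S,6S)-3-[(1S)-1-hydroxy-2-methylprop-2-en-1-yl]-1-methyl-4-(prop-1-en-2-yl)-7-oxabicyclo[4.1.0]heptan-2-one, via lithium enolate 4 (not isolated), via titanium enolate 5 (not isolated)
Conditions: LiN(iPr)2, THF, −78 °C; ClTi(OiPr)3, −78 → −40 °C; 3, −78 °C; then H2O
Reagents that add atoms: methacrolein (3), C=C(C)C=O
Why: Directed aldol addition of the kinetic C8 enolate; the aldehyde approaches anti to the neighbouring isopropenyl group (8S, also the diequatorial thermodynamic isomer), and Ti(OiPr)3 enolates of cyclic ketones favour the syn adduct, which sets 9S.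

**Step 3**
Reactants: 6 syn-aldol adduct; 7 allylmagnesium bromide
Product: 8 (1S,2R,3S,4S,6S)-3-[(1S)-1-hydroxy-2-methylprop-2-en-1-yl]-1-methyl-2-(prop-2-en-1-yl)-4-(prop-1-en-2-yl)-7-oxabicyclo[4.1.0]heptan-2-ol
Conditions: CH2=CHCH2MgBr (2.5 equiv), THF, −78 °C; then H2O
Reagents that add atoms: allylmagnesium bromide (7), C=CC[Mg]Br
Why: Grignard 1,2-addition to the hindered ketone; equatorial attack anti to the oxirane oxygen gives the axial 3-OH (3R) with the allyl group trans-diequatorial to the C9 arm, and since this centre is erased in step 8 its ratio does not affect the end product.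

**Step 4**
Reactants: 8 allyl carbinol
Product: 9 trans-fused decalin diol (3R,4S,5S,7S,8S,9S)-4,5-epoxy-3,8-cyclogermacra-1(10),11-diene-3,9-diol (ring B = C3-C2-C1=C10(CH3)-C9(OH)-C8; 3-OH axial; 9-OH equatorial and cis to H-8)
Conditions: second-generation Grubbs catalyst (5 mol %), CH2Cl2 (0.01 M), 40 °C
Reagents that add atoms: none
Why: Ring-closing metathesis of two trans-diequatorial arms to a cyclohexene is fast and can only give the Z C1=C10 olefin; the isopropenyl group stays out because it could close only to a strained bicyclo[3.3.1]nonene from a diaxial conformer.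

**Step 5**
Reactants: 9 decalin diol
Product: 10 (1R,3R,4S,5S,7S,8S,9S,10S)-1,10:4,5-diepoxy-3,8-cyclogermacr-11-ene-3,9-diol (new oxirane cis to 9-OH)
Conditions: mCPBA (1.05 equiv), CH2Cl2, −20 °C
Reagents that add atoms: 3-chloroperoxybenzoic acid, O=C(OO)c1cccc(Cl)c1
Why: Henbest hydroxyl-directed peracid epoxidation; the pseudo-equatorial allylic 9-OH hydrogen-bonds the peracid and delivers oxygen to its own face while the axial 3-OH shields the other face, which sets C1 and C10, and the trisubstituted ring olefin reacts ahead of the 1,1-disubstituted isopropenyl group as in limonene.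

**Step 6**
Reactants: 10 diepoxy diol
Product: 11 (1R,3R,4S,5S,7S,8S,9S,10R)-1,10:4,5-diepoxy-3-hydroxy-3,8-cyclogermacr-11-en-9-yl acetate
Conditions: Ac2O, DMAP (cat.), pyridine, rt
Reagents that add atoms: acetic anhydride, CC(=O)OC(C)=O
Why: DMAP-catalysed acylation takes the secondary 9-OH and leaves the tertiary axial 3-OH free; no stereocentre is touched.

**Step 7**
Reactants: 12 (diacetoxyiodo)benzene PhI(OAc)2; 13 3-methylbut-2-enoic acid (senecioic acid)
Product: 14 bis(3-methylbut-2-enoyloxy)(phenyl)-λ3-iodane
Conditions: 13 (2.05 equiv), PhCl, 50 °C, reduced pressure (AcOH distilled off)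
Reagents that add atoms: 3-methylbut-2-enoic acid (13), CC(C)=CC(=O)O
Why: Carboxylate ligand exchange at trivalent iodine is driven to completion by removing the more volatile acetic acid.

**Step 8**
Reactants: 11 decalin hydroxy acetate; 14 bis(senecioyloxy)iodobenzene
Product: 17 (1R,4S,5S,7R,8S,9S,10R)-9-acetoxy-1,10:4,5-diepoxy-3-oxogermacr-11-en-8-yl 3-methylbut-2-enoate, via alkoxyiodane 15 (not isolated), via bridged acyloxy ketal 16 (not isolated)
Conditions: 14 (1.3 equiv), 2,6-di-tert-butylpyridine (0.3 equiv), 4 Å MS, (CF3)2CHOH/CH2Cl2 1:4, dark, −20 °C → rt; evaporate; DMAP (0.2 equiv), CH2Cl2, rt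
Reagents that add atoms: bis(3-methylbut-2-enoyloxy)(phenyl)-λ3-iodane (14), CC(C)=CC(=O)OI(OC(=O)C=C(C)C)c1ccccc1
Why: Proposed new method: ligand exchange places the tertiary 3-oxygen on trivalent iodine (15); in the ionising, non-nucleophilic medium and in the dark, PhI departs from oxygen as a hypernucleofuge while the antiperiplanar C3–C8 bond migrates to that oxygen in a concerted 1,2-shift, so the C8–O bond forms with retention (8S) and the fusion bond is exchanged for the ten-membered ring; C8 (secondary alkyl) should out-migrate C2 (primary) and the electron-poor, cyclopropane-like oxiranyl C4; the bridged oxocarbenium ion collapses with its senecioate counter-ion to acyloxy ketal 16; DMAP then removes the acyl group, the hemiketal alkoxide opens to the 3-ketone, and the freed 8-alkoxide is re-acylated; the closest known reaction types are the Criegee rearrangement of 9-decalyl peresters to 1-acyloxy-1,6-epoxycyclodecanes (same skeletal change, carboxylate as the leaving group on oxygen) and the aryl carbon-to-oxygen shift of tertiary benzylic alcohols with trivalent-iodine reagents, whereas alkyl migration from a free tertiary alcohol and the acyl relay are new.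

**Step 9**
Reactants: 17 keto ester
Product: 18 (1R,3S,4R,5S,7R,8S,9S,10R)-9-acetoxy-1,10:4,5-diepoxy-3-hydroxygermacr-11-en-8-yl 3-methylbut-2-enoate (3-OH trans to the 4,5-oxirane oxygen)
Conditions: (R)-2-methyl-CBS-oxazaborolidine (0.5 equiv), catecholborane (2 equiv), toluene, −78 → −40 °C; aqueous work-up
Reagents that add atoms: none
Why: Corey–Bakshi–Shibata reduction; the catalyst binds the carbonyl lone pair anti to the quaternary C4 (large group) and next to C2H2 (small group), so the R catalyst gives 3S (the mirror image of the S catalyst turning acetophenone into the R alcohol), and catecholborane at low temperature spares the isopropenyl group, the enoate, the acetate and both oxiranes.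

**Step 10**
Reactants: 18 3S alcohol; 19 angelic acid ((Z)-2-methylbut-2-enoic acid)
Product: 21 target (1R,3S,4S,5S,7R,8S,9S,10R)-9-acetoxy-1,10:4,5-diepoxy-8-(3-methylbut-2-enoyloxy)germacr-11-en-3-yl (Z)-2-methylbut-2-enoate, via mixed anhydride 20 (not isolated)
Conditions: 19, 2,4,6-trichlorobenzoyl chloride, Et3N, toluene, rt; then 18, 75 °C
Reagents that add atoms: angelic acid (19), C/C=C(/C)C(=O)O
Why: Yamaguchi mixed-anhydride esterification; the alcohol attacks the less shielded angeloyl carbonyl, the C3–O bond is not broken so 3S is kept, and leaving out a nucleophilic catalyst keeps the Z enoate from isomerising to tiglate.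

**Compound list**
1 | (S)-(+)-carvone | C=C(C)[C@H]1CC=C(C)C(=O)C1 | starting material
2 | carvone oxide, (1S,4S,6S)-1-methyl-4-(prop-1-en-2-yl)-7-oxabicyclo[4.1.0]heptan-2-one | C=C(C)[C@H]1C[C@@H]2O[C@]2(C)C(=O)C1 | intermediate
3 | methacrolein | C=C(C)C=O | starting material
4 | lithium enolate of 2 (C3–OLi, C3=C8) | C=C(C)[C@H]1C[C@@H]2O[C@]2(C)C([O-])=C1.[Li+] | intermediate (not isolated)
5 | triisopropoxytitanium enolate of 2 | C=C(C)[C@H]1C[C@@H]2O[C@]2(C)C(O[Ti](OC(C)C)(OC(C)C)OC(C)C)=C1 | intermediate (not isolated)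
6 | syn-aldol adduct (8S,9S; side chain trans to isopropenyl) | C=C(C)[C@H]1C[C@@H]2O[C@]2(C)C(=O)[C@@H]1[C@H](O)C(C)=C | intermediate
7 | allylmagnesium bromide | C=CC[Mg]Br | starting material
8 | allyl carbinol (3R; allyl trans to the C9 arm) | C=C(C)[C@H]1C[C@@H]2O[C@]2(C)[C@@](O)(CC=C)[C@@H]1[C@H](O)C(C)=C | intermediate
9 | trans-decalin diol, 4,5-epoxy-3,8-cyclogermacra-1(10),11-diene-3,9-diol | C=C(C)[C@H]1C[C@@H]2O[C@]2(C)[C@@]3(O)CC=C(C)[C@@H](O)[C@H]13 | intermediate
10 | 1,10:4,5-diepoxy-3,8-cyclogermacr-11-ene-3,9-diol (1,10-oxirane cis to 9-OH) | C=C(C)[C@H]1C[C@@H]2O[C@]2(C)[C@@]3(O)C[C@H]4O[C@@]4(C)[C@@H](O)[C@H]13 | intermediate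
11 | 9-acetate of 10 | C=C(C)[C@H]1C[C@@H]2O[C@]2(C)[C@@]3(O)C[C@H]4O[C@@]4(C)[C@@H](OC(C)=O)[C@H]13 | intermediate
12 | (diacetoxyiodo)benzene | CC(=O)OI(OC(C)=O)c1ccccc1 | starting material
13 | 3-methylbut-2-enoic acid (senecioic acid) | CC(C)=CC(=O)O | starting material
14 | bis(3-methylbut-2-enoyloxy)(phenyl)-λ3-iodane | CC(C)=CC(=O)OI(OC(=O)C=C(C)C)c1ccccc1 | intermediate
15 | 3-O-[phenyl(senecioyloxy)-λ3-iodanyl] derivative of 11 | C=C(C)[C@H]1C[C@@H]2O[C@]2(C)[C@@]3(OI(OC(=O)C=C(C)C)c5ccccc5)C[C@H]4O[C@@]4(C)[C@@H](OC(C)=O)[C@H]13 | intermediate (not isolated)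
16 | bridged acyloxy ketal: 3-senecioyloxy-3,8-epoxide of the ring-expanded skeleton (11-oxabicyclo[4.4.1]undecane core) | C=C(C)[C@H]1C[C@@H]2O[C@]2(C)[C@]3(OC(=O)C=C(C)C)C[C@H]4O[C@@]4(C)[C@@H](OC(C)=O)[C@H]1O3 | intermediate (not isolated)
17 | 3-oxo 8-senecioate 9-acetate (ten-membered ring) | C=C(C)[C@H]1C[C@@H]2O[C@]2(C)C(=O)C[C@H]2O[C@@]2(C)[C@@H](OC(C)=O)[C@H]1OC(=O)C=C(C)C | intermediate
18 | 3S alcohol | C=C(C)[C@H]1C[C@@H]2O[C@]2(C)[C@@H](O)C[C@H]2O[C@@]2(C)[C@@H](OC(C)=O)[C@H]1OC(=O)C=C(C)C | intermediate
19 | angelic acid | C/C=C(/C)C(=O)O | starting material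
20 | angelic 2,4,6-trichlorobenzoic anhydride | C/C=C(/C)C(=O)OC(=O)c1c(Cl)cc(Cl)cc1Cl | intermediate (not isolated)
21 | CNP0276917.1 | C=C(C)[C@H]1C[C@@H]2O[C@]2(C)[C@@H](OC(=O)/C(C)=C\C)C[C@H]2O[C@@]2(C)[C@@H](OC(C)=O)[C@H]1OC(=O)C=C(C)C | target

Total step count: 10. Longest linear sequence: 9 (steps 1–6 and 8–10; step 7 is a side branch).

**Steps most likely to fail: 8, 2 and 9**

**Step 8 (the new step).**
- Failure modes: O–I homolysis could take over. The 3-hydroxy-4,5-epoxide could undergo a semipinacol shift in the ionising solvent. The acetyl group could migrate from O9 to O8 during the relay.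
- Fallback: this uses known radical chemistry and runs from 11 back to 17. Acid 13 and Pb(OAc)4 are exchanged (toluene, reduced pressure) to lead tetrakis(3-methylbut-2-enoate) F5.
- Alcohol 11 is then heated with F5 in benzene. This is the lead tetracarboxylate β-fragmentation that opens ring-fusion tertiary alcohols, such as 5-hydroxy steroids, to ten-membered ketones.
- The 3-alkoxy radical cleaves the C3–C8 bond, because the secondary radical is preferred over primary C2 and oxiranyl C4. Tetravalent lead oxidises the C8 radical and passes on a senecioate ligand to give 17.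
- In this fallback the face at C8 is no longer fixed by a concerted shift, so the 8S ester would have to be separated chromatographically.

**Step 2.**
- Failure mode: the syn preference of the titanium enolate may be low with an α-branched enal.
- Fallback: this sets C9 by substrate-controlled hydride delivery in ring B instead of in the aldol, and runs from 2 back to 9.
- The plain lithium aldol of 4 with 3 gives mainly the anti aldol adduct F1. Allylmagnesium bromide converts it to the allyl carbinol F2.
- Ring-closing metathesis then gives the axial-9-OH decalin diol F3, and MnO2 oxidises it to the decalin enone F4. Any 9 formed alongside is oxidised to the same enone, so both C9 epimers converge.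
- Luche reduction (NaBH4, CeCl3·7H2O, MeOH, −78 °C) adds hydride axially and returns the equatorial 9S alcohol 9.

**Step 9.**
- Failure mode: the catalyst-preferred face may be the transannularly shielded face of the macrocyclic ketone.
- Fallback: this uses chelate control followed by invertive C–O bond formation, and runs from 17 to 21.
- Zn(BH4)2 (Et2O, −20 °C) reduces the α,β-epoxy ketone through the carbonyl/oxirane chelate to the cis-epoxy alcohol, the 3R alcohol F6.
- A Mitsunobu reaction of F6 with angelic acid 19 (PPh3, DIAD, toluene, 0 °C) inverts C3 and installs the angelate in one operation, giving 21 directly.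

**Further compounds**
F1 | step 2 | anti aldol adduct (9R epimer of 6) | C=C(C)[C@H]1C[C@@H]2O[C@]2(C)C(=O)[C@@H]1[C@@H](O)C(C)=C
F2 | step 2 | allyl carbinol (9R epimer of 8) | C=C(C)[C@H]1C[C@@H]2O[C@]2(C)[C@@](O)(CC=C)[C@@H]1[C@@H](O)C(C)=C
F3 | step 2 | axial-9-OH decalin diol (9R epimer of 9) | C=C(C)[C@H]1C[C@@H]2O[C@]2(C)[C@@]3(O)CC=C(C)[C@H](O)[C@H]13
F4 | step 2 | decalin enone (9-oxo analogue of 9) | C=C(C)[C@H]1C[C@@H]2O[C@]2(C)[C@@]3(O)CC=C(C)C(=O)[C@H]13
F5 | step 8 | lead tetrakis(3-methylbut-2-enoate) | CC(C)=CC(=O)[O-].CC(C)=CC(=O)[O-].CC(C)=CC(=O)[O-].CC(C)=CC(=O)[O-].[Pb+4]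
F6 | step 9 | 3R alcohol (3-epimer of 18) | C=C(C)[C@H]1C[C@@H]2O[C@]2(C)[C@H](O)C[C@H]2O[C@@]2(C)[C@@H](OC(C)=O)[C@H]1OC(=O)C=C(C)C
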